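The protic impurity in the flask is a small part of the partner charge, 2.50%, yet it stands at 100 times the free catalyst charged, so what does it attack?

all flasks: free catalyst 0.10 mM

| flask | substrate | partner | protic impurity | remark |
|---|---|---|---|---|
| south | 0.10 M | 0.40 M | 0.0067 M | run made earlier |
| south-east | 0.10 M | 0.40 M | 0.015 M | run made earlier |
| north-east | 0.15 M | 0.40 M | 0.010 M | run made earlier |
| flask | 0.10 M | 0.400 M | 0.0100 M |  |

| run | time / h | target / % |
|---|---|---|
| south | 0.667 | 29.3 |
| south | 1.50 | 58.7 |
| south | 3.00 | 91.1 |
| south | 5.00 | 100.6 |
| south-east | 0.667 | 27.7 |
| south-east | 1.50 | 56.8 |
| south-east | 3.00 | 91.2 |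
| south-east | 5.00 | 100.1 |
| north-east | 1.33 | 39.9 |
| north-east | 2.50 | 64.1 |
| north-east | 4.00 | 90.8 |
| north-east | 5.00 | 96.1 |

(readings scatter by 1 percentage point)

- no earlier run changes the charge of free catalyst; that part of a forecast is a guess
- no earlier run changes the charge of partner; that part of a forecast is a guess

* apparent order in free catalyst when 50% of the substrate are converted (percent change of the rate of making target for one percent more free catalyst charged)
* apparent order in partner when 50% of the substrate are converted (percent change of the rate of making target for one percent more partner charged)

Raising the impurity from 0.0067 M to 0.015 M moves the reading at 1.50 h from 58.7% in the south run to 56.8% in the south-east run. I therefore take the catalyst as untouched by the impurity; no run varies its charge, so order 1 in free catalyst is a guess.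

I assume the impurity quenches partner one for one, and quickly. How much partner is then free in the flask at 50% conversion? Substrate is the limiting reagent, and at one partner per substrate, as I assume, that conversion costs 12.5% of the partner charge. This leaves the free partner share, the fraction of the partner charge still unconsumed at a given conversion: 85.0%.

What does extra partner charge do? At fixed conversion and fixed impurity both deductions stay the same amounts, so in this flask one percent more partner charge raises free partner by 1.18 percent, and the order in the charge is the order in free partner divided by the free share.

How large is that order in free partner? From the interval ending at 1.50 h to the one ending at 3.00 h in the south run, the rate read from the target readings falls by a factor 1.63, while the mean substrate reckoned from the same readings falls by 2.23. So these readings put substrate's order below 1. No run varies partner, so I guess 0.5 for substrate and 0.5 for free partner, which gives 0.588 in the partner charge.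

The forecast gives 0.95 (0.6 to 1.1) in free catalyst and 0.7 (0.2 to 1.05) in partner, noting “Partner order is unobserved.”

The flask gives 1.0 in free catalyst and 0.65 in partner; multiplied by the free share, the second becomes an order of 0.552 in free partner, against my 0.5.

    substrate + free catalyst → catalyst intermediate A (k = 7.10 M⁻¹ s⁻¹)
    catalyst intermediate A ⇌ catalyst intermediate B (K = 4.00, k = 27.0 s⁻¹)
    partner + catalyst intermediate B → catalyst intermediate C (k = 0.630 M⁻¹ s⁻¹)
    catalyst intermediate C → released group + catalyst intermediate D (k = 5.10 s⁻¹)
    catalyst intermediate D → free catalyst + target (k = 0.840 s⁻¹)
    partner + protic impurity → quenched reagent (k = 0.650 M⁻¹ s⁻¹)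
    free catalyst + released group ⇌ idle complex (K = 3.80 M⁻¹, k = 0.0330 M⁻¹ s⁻¹)

At 4.00 h the flask holds 98.2% target, and carrying the free share on to that conversion gives 73.0% of the partner charge, where the flask stands at 73.0%.

The data stem from a simulated flask with constants of no real substance; noise was put on by code.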